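**Plan**

1. The core is numbered as a pyrrolo[2,3-b]indoline (N1, C2, C3, C3a, C3b, C4–C7, C7a, N8, C8a) with the furan fused at C4–C5 and its oxygen on C4. The retrosynthesis first raises C2 to a lactam carbonyl and removes C7–Br, then cuts N8–C7a and C3b–C3a together, giving a benzofuran-6,7-yne and a five-membered unsaturated lactam that already holds N1, C2, C3, C3a (with prenyl) and C8a–N8H.
2. Enabling feature: N8–C8a–C3a are three contiguous atoms shared by the cis-fused pyrrolidine and indoline rings. At the lactam oxidation level C3a is the β-carbon of an enone-type acceptor and the N8 carbamate is an N–H acid, so an aryne can be inserted between N8 and C3a. The furan oxygen on C4, next to C3b, polarises the aryne so that nitrogen adds at C7a and the carbanion arises on C3b.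
3. Forward order: the furan ring is built on the benzene ring (Sonogashira/cyclisation) and the arene is turned into an ortho-silyl triflate. The lactam ring is taken from N-methyl-L-pyroglutamic acid and prenylated. The annulation closes the indoline ring and completes the tetracycle; deprotection, bromination at C7 and lactam reduction follow.
4. Stereochemistry: C8a is the α-carbon of L-glutamic acid, carried through a Curtius rearrangement with retention. C3a is set in the annulation, because the aryl anion is held on N8 and can reach only the face of C3a syn to N8 (cis 5/5 fusion).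
5. Helpers: the C2 carbonyl (acceptor and aminal stabiliser, removed by alane), the Teoc group on N8 (N–H acidity, removed by fluoride) and a TBS ether on the tertiary alcohol.

Key step: step 8

Assumption: N-methyl-L-pyroglutamic acid 11 and 4-iodoresorcinol 1 are taken as purchasable; in the monocyclic lactams the atom labels of the final core are used (C8a aminal carbon, C3a β-carbon, C3 α-carbon, C2 carbonyl carbon).

**Route**

Step 1
Reactants: 1 4-iodobenzene-1,3-diol; 2 2-methylbut-3-yn-2-ol
Product: 4 2-(2-hydroxypropan-2-yl)-1-benzofuran-6-ol, via 4-alkynylresorcinol 3 (not isolated)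
Conditions: PdCl2(PPh3)2 (3 mol %), CuI (5 mol %), Et3N, DMF, 60 °C
Reagents that add atoms: none
Why: Sonogashira coupling at the C–I bond followed by 5-endo-dig cyclisation of the one hydroxyl that is ortho to the alkyne should give the 2-substituted benzofuran with the other hydroxyl at C6.

Step 2
Reactants: 4 2-(2-hydroxypropan-2-yl)-1-benzofuran-6-ol
Product: 5 2-(2-hydroxypropan-2-yl)-1-benzofuran-6-yl N-isopropylcarbamate
Conditions: i-PrNCO (1.2 equiv), Et3N (0.2 equiv), CH2Cl2, 23 °C
Reagents that add atoms: isopropyl isocyanate CC(C)N=C=O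
Why: Base-catalysed carbamoylation of the phenol by the isocyanate should leave the hindered tertiary alcohol alone and installs a directing group that can later be removed without acid.

Step 3
Reactants: 5 2-(2-hydroxypropan-2-yl)-1-benzofuran-6-yl N-isopropylcarbamate
Product: 8 2-[2-(tert-butyldimethylsilyloxy)propan-2-yl]-7-(trimethylsilyl)-1-benzofuran-6-yl N-isopropylcarbamate, via N-silyl O-silyl carbamate 6 (not isolated), via C7-silylated carbamate 7 (not isolated)
Conditions: t-BuMe2SiOTf (2.2 equiv), TMEDA, Et2O, 0 to 23 °C; n-BuLi (1.5 equiv), TMEDA, −78 °C; Me3SiCl, −78 to 23 °C; aq. NH4Cl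
Reagents that add atoms: tert-butyldimethylsilyl trifluoromethanesulfonate CC(C)(C)[Si](C)(C)OS(=O)(=O)C(F)(F)F; chlorotrimethylsilane C[Si](C)(C)Cl
Why: Directed ortho metalation after in situ silylation of the carbamate N–H and the tertiary O–H should remove H-7, the proton flanked by the carbamate oxygen and the furan oxygen, and Me3SiCl traps the aryllithium; the N–Si bond is hydrolysed on work-up while the tertiary silyl ether stays as protection.

Step 4
Reactants: 8 2-[2-(tert-butyldimethylsilyloxy)propan-2-yl]-7-(trimethylsilyl)-1-benzofuran-6-yl N-isopropylcarbamate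
Product: 10 2-[2-(tert-butyldimethylsilyloxy)propan-2-yl]-7-(trimethylsilyl)-1-benzofuran-6-yl trifluoromethanesulfonate, via silylphenol 9 (not isolated)
Conditions: DBU, Et2NH, MeCN, 40 °C; then PhNTf2, 23 °C
Reagents that add atoms: N-phenylbis(trifluoromethanesulfonimide) O=S(=O)(N(c1ccccc1)S(=O)(=O)C(F)(F)F)C(F)(F)F
Why: E1cB cleavage of the N-monoalkyl aryl carbamate (the isocyanate is captured by Et2NH) and sulfonylation of the phenoxide in the same flask should give the ortho-silylaryl triflate, a fluoride-triggered aryne precursor, without any acid touching the ionisable furyl carbinol ether.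

Step 5
Reactants: 11 (S)-1-methyl-5-oxopyrrolidine-2-carboxylic acid
Product: 14 2-(trimethylsilyl)ethyl N-[(2S)-1-methyl-5-oxopyrrolidin-2-yl]carbamate, via acyl azide 12 (not isolated), via isocyanate 13 (not isolated)
Conditions: (PhO)2P(O)N3, Et3N, toluene, 23 then 80 °C; Me3SiCH2CH2OH, 80 °C
Reagents that add atoms: diphenylphosphoryl azide [N-]=[N+]=NP(=O)(Oc1ccccc1)Oc1ccccc1; 2-(trimethylsilyl)ethanol C[Si](C)(C)CCO
Why: In the Curtius rearrangement the stereogenic carbon migrates with retention and the α-amido isocyanate is captured by the alcohol, so the α-carbon of glutamic acid becomes the (S)-configured N,N-aminal carbon (future C8a) bearing a fluoride-labile carbamate.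

Step 6
Reactants: 14 2-(trimethylsilyl)ethyl N-[(2S)-1-methyl-5-oxopyrrolidin-2-yl]carbamate
Product: 16 2-(trimethylsilyl)ethyl N-[(2S)-1-methyl-5-oxo-2,5-dihydro-1H-pyrrol-2-yl]carbamate, via selenide 15 (not isolated)
Conditions: LiN(i-Pr)2 (2.2 equiv), THF, −78 °C; PhSeCl; work-up; 30% H2O2, pyridine, CH2Cl2, 0 to 23 °C
Reagents that add atoms: none
Why: α-Selenenylation of the lactam enolate (formed by the second equivalent of base after N–H deprotonation) and selenoxide syn-elimination should introduce the C3–C3a double bond without involving the aminal carbon.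

Step 7
Reactants: 16 2-(trimethylsilyl)ethyl N-[(2S)-1-methyl-5-oxo-2,5-dihydro-1H-pyrrol-2-yl]carbamate; 17 prenylmagnesium chloride
Product: 19 2-(trimethylsilyl)ethyl N-[(2S)-1-methyl-3-(3-methylbut-2-en-1-yl)-5-oxo-2,5-dihydro-1H-pyrrol-2-yl]carbamate, via prenyl selenide 18 (not isolated)
Conditions: LiN(SiMe3)2 (1.0 equiv), THF, −78 °C; 17 (1.5 equiv), CuBr·SMe2 (15 mol %), Me3SiCl, −78 °C; PhSeCl, −78 to 0 °C; work-up; mCPBA (1.0 equiv), CH2Cl2, −78 °C, then i-Pr2NH, to 23 °C
Reagents that add atoms: none
Why: Copper-catalysed, Me3SiCl-accelerated conjugate addition of the allylic Grignard reagent through its unsubstituted terminus, selenenylation of the enolate anti to the new group and selenoxide syn-elimination with the cis hydrogen on C3a should return the unsaturated lactam prenylated at the β-carbon; the two transient stereocentres are erased and the aminal carbon is untouched.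

Step 8
Reactants: 10 2-[2-(tert-butyldimethylsilyloxy)propan-2-yl]-7-(trimethylsilyl)-1-benzofuran-6-yl trifluoromethanesulfonate; 19 2-(trimethylsilyl)ethyl N-[(2S)-1-methyl-3-(3-methylbut-2-en-1-yl)-5-oxo-2,5-dihydro-1H-pyrrol-2-yl]carbamate
Product: 21 N8-Teoc O-TBS tetracyclic lactam (cis-fused pyrroloindolin-2-one with quaternary C3a), via benzofuranyne 20 (not isolated)
Conditions: Bu4N[Ph3SiF2] (2.5 equiv), THF, 23 °C, 10 (1.3 equiv) added slowly
Reagents that add atoms: none
Why: Proposed new method: fluoride should unmask 6,7-benzofuranyne 20 from 10, the carbamate nitrogen of 19 should add to the aryne carbon that becomes C7a, and the aryl anion left on C3b should add to C3a, the fully substituted β-carbon of the unsaturated lactam, the C3 enolate being protonated by the N–H of the next molecule of 19. The closest known reaction type is the aryne N–H insertion/intramolecular conjugate-addition annulation that turns N-carbamoyl amino enoates and ortho-silylaryl triflates into indolines; new are the cyclic γ-carbamoylamino enone partner and the quaternary carbon. One ring, the indoline ring (C3b, C7a, N8, C8a, C3a), is closed by a 5-exo-trig conjugate addition, which at the same stroke completes the cis-fused tetracycle. C3a is controlled by C8a: the anion hangs on N8 and can reach only the face of the lactam syn to N8, so the (S)-aminal carbon is relayed into (S)-C3a with the obligatory cis ring fusion. The step needs N-attack at the aryne carbon remote from the furan oxygen (secured by the inductive polarisation of the aryne by that oxygen, which places the carbanion next to it), conjugate addition in preference to attack on the lactam or carbamate carbonyl (the fused five-membered transition state is preferred to the bridged six-membered or the four-membered one) and an intact aminal centre (N–H deprotonation comes first and disfavours removal of H-8a). The fluorosilicate should attack the aryl–silicon bond activated by the ortho triflate much faster than the tertiary silyl ether or the N-deprotonated 2-silylethyl carbamate.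

Step 9
Reactants: 21 N8-Teoc O-TBS tetracyclic lactam
Product: 22 N8-H tetracyclic lactam with free tertiary alcohol
Conditions: Bu4NF (4 equiv), THF, 0 to 40 °C
Reagents that add atoms: none
Why: Fluoride-induced β-elimination of the 2-(trimethylsilyl)ethyl carbamate (loss of ethene and CO2) should free N8–H and the same reagent cleaves the tertiary silyl ether, under basic conditions that spare the acid-labile furyl carbinol and the stereocentres.

Step 10
Reactants: 22 N8-H tetracyclic lactam
Product: 23 7-bromo tetracyclic lactam
Conditions: NBS (1.0 equiv), CH2Cl2, −78 to −40 °C, dark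
Reagents that add atoms: N-bromosuccinimide O=C1CCC(=O)N1Br
Why: In this electrophilic aromatic substitution C7 is ortho to the free N8–H and para to the furan oxygen while the position para to N8 is ring-fused, so one equivalent of NBS at low temperature should brominate the arene faster than the trisubstituted alkene or the furan carbon.

Step 11
Reactants: 23 7-bromo tetracyclic lactam
Product: 24 target CNP0306513.1
Conditions: AlH3·NMe2Et (4 equiv), THF, 0 to 23 °C; Na2SO4·10H2O
Reagents that add atoms: none
Why: Alane reduction of the tertiary lactam to the amine (C2=O to CH2) removes the activating carbonyl and should leave the aryl bromide, the alkene, the aminal and both stereocentres untouched.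

**Compound list**

1 | 4-iodobenzene-1,3-diol (4-iodoresorcinol) | Oc1ccc(I)c(O)c1 | starting material
2 | 2-methylbut-3-yn-2-ol | CC(C)(O)C#C | starting material
3 | 4-(3-hydroxy-3-methylbut-1-yn-1-yl)benzene-1,3-diol | CC(C)(O)C#Cc1ccc(O)cc1O | intermediate
4 | 2-(2-hydroxypropan-2-yl)-1-benzofuran-6-ol | CC(C)(O)c1cc2ccc(O)cc2o1 | intermediate
5 | 2-(2-hydroxypropan-2-yl)-1-benzofuran-6-yl N-isopropylcarbamate | CC(C)NC(=O)Oc1ccc2cc(C(C)(C)O)oc2c1 | intermediate
6 | N-TBS, O-TBS derivative of 5 (silylated on the carbamate nitrogen and the tertiary oxygen) | CC(C)N([Si](C)(C)C(C)(C)C)C(=O)Oc1ccc2cc(C(C)(C)O[Si](C)(C)C(C)(C)C)oc2c1 | intermediate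
7 | 7-trimethylsilyl derivative of 6 | CC(C)N([Si](C)(C)C(C)(C)C)C(=O)Oc1ccc2cc(C(C)(C)O[Si](C)(C)C(C)(C)C)oc2c1[Si](C)(C)C | intermediate
8 | 2-[2-(tert-butyldimethylsilyloxy)propan-2-yl]-7-(trimethylsilyl)-1-benzofuran-6-yl N-isopropylcarbamate | CC(C)NC(=O)Oc1ccc2cc(C(C)(C)O[Si](C)(C)C(C)(C)C)oc2c1[Si](C)(C)C | intermediate
9 | 2-[2-(tert-butyldimethylsilyloxy)propan-2-yl]-7-(trimethylsilyl)-1-benzofuran-6-ol | CC(C)(O[Si](C)(C)C(C)(C)C)c1cc2ccc(O)c([Si](C)(C)C)c2o1 | intermediate
10 | 2-[2-(tert-butyldimethylsilyloxy)propan-2-yl]-7-(trimethylsilyl)-1-benzofuran-6-yl trifluoromethanesulfonate | CC(C)(O[Si](C)(C)C(C)(C)C)c1cc2ccc(OS(=O)(=O)C(F)(F)F)c([Si](C)(C)C)c2o1 | intermediate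
11 | (S)-1-methyl-5-oxopyrrolidine-2-carboxylic acid (N-methyl-L-pyroglutamic acid) | OC(=O)[C@@H]1CCC(=O)N1C | starting material
12 | acyl azide of 11, configuration unchanged | [N-]=[N+]=NC(=O)[C@@H]1CCC(=O)N1C | intermediate
13 | 5-isocyanato-1-methylpyrrolidin-2-one, spatial arrangement of 11 retained | O=C=N[C@@H]1CCC(=O)N1C | intermediate
14 | 2-(trimethylsilyl)ethyl N-[(2S)-1-methyl-5-oxopyrrolidin-2-yl]carbamate | C[Si](C)(C)CCOC(=O)N[C@@H]1CCC(=O)N1C | intermediate
15 | 2-(trimethylsilyl)ethyl N-[(2S)-1-methyl-5-oxo-4-(phenylselanyl)pyrrolidin-2-yl]carbamate, both epimers at the selenium-bearing carbon | C[Si](C)(C)CCOC(=O)N[C@@H]1CC([Se]c2ccccc2)C(=O)N1C | intermediate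
16 | 2-(trimethylsilyl)ethyl N-[(2S)-1-methyl-5-oxo-2,5-dihydro-1H-pyrrol-2-yl]carbamate | C[Si](C)(C)CCOC(=O)N[C@@H]1C=CC(=O)N1C | intermediate
17 | prenylmagnesium chloride (3-methylbut-2-en-1-ylmagnesium chloride) | CC(C)=CC[Mg]Cl | starting material
18 | 2-(trimethylsilyl)ethyl N-[(2S)-1-methyl-3-(3-methylbut-2-en-1-yl)-5-oxo-4-(phenylselanyl)pyrrolidin-2-yl]carbamate, expected 2,3-trans-3,4-trans isomer | C[Si](C)(C)CCOC(=O)N[C@@H]1[C@@H](CC=C(C)C)[C@H]([Se]c2ccccc2)C(=O)N1C | intermediate
19 | 2-(trimethylsilyl)ethyl N-[(2S)-1-methyl-3-(3-methylbut-2-en-1-yl)-5-oxo-2,5-dihydro-1H-pyrrol-2-yl]carbamate | C[Si](C)(C)CCOC(=O)N[C@@H]1C(CC=C(C)C)=CC(=O)N1C | intermediate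
20 | 2-[2-(tert-butyldimethylsilyloxy)propan-2-yl]-6,7-didehydro-1-benzofuran (6,7-benzofuranyne) | CC(C)(O[Si](C)(C)C(C)(C)C)C1=CC2=C(O1)C#CC=C2 | intermediate
21 | cis-fused 1-methyl-3a-prenyl-pyrrolo[2,3-b]indolin-2-one with furan fused at C4–C5 (oxygen on C4, 2-(TBS-oxy)propan-2-yl on the furan carbon next to oxygen) and Teoc on N8; (3aS,8aR) by the sequence rules because the carbamate outranks N1, spatial arrangement as in the target | CC(C)=CC[C@@]12CC(=O)N(C)[C@@H]1N(C(=O)OCC[Si](C)(C)C)c1ccc3cc(C(C)(C)O[Si](C)(C)C(C)(C)C)oc3c12 | intermediate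
22 | (3aS,8aS) N8-H lactam: as 21 without Teoc and with the free 2-hydroxypropan-2-yl group | CC(C)=CC[C@@]12CC(=O)N(C)[C@@H]1Nc1ccc3cc(C(C)(C)O)oc3c12 | intermediate
23 | (3aS,8aS) 7-bromo derivative of 22 (bromine ortho to N8) | CC(C)=CC[C@@]12CC(=O)N(C)[C@@H]1Nc1c(Br)cc3cc(C(C)(C)O)oc3c12 | intermediate
24 | CNP0306513.1, (3aS,8aS) | CC(C)=CC[C@@]12CCN(C)[C@@H]1Nc1c(Br)cc3cc(C(C)(C)O)oc3c12 | target

**Count and risks**

Total steps: 11. Longest linear sequence: 8 steps (steps 1–4 and 8–11); the lactam branch contributes 3 steps before the convergence.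

Steps most likely to fail:

1. Step 8 (Proposed new method). Protonation of the aryl anion by the carbamate N–H or by trace water may outrun ring closure onto the fully substituted β-carbon and leave only N-arylation; N–H addition of the weakly acidic carbamate may also be slow, and fluoride may cleave the Teoc group early. The fallback uses known chemistry and sets out from 10 and 19. The aryne is generated with CsF in MeCN in the presence of perfluorohexyl iodide, so that the aryl anion formed after N-arylation is intercepted by iodine transfer (three-component aryne amination–halogenation). This should give the ortho-iodo N-aryl carbamate F1, with nitrogen and iodine placed by the same aryne polarisation. A tin-hydride-mediated 5-exo-trig aryl radical conjugate cyclisation (Bu3SnH, AIBN, benzene, 80 °C) then forms the same C3b–C3a bond, again only on the face syn to N8, and the route is rejoined at 21.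

2. Step 10. Electrophilic bromine may be consumed by the trisubstituted double bond (bromonium formation, capture by N8) in competition with the arene, or a second bromination may follow. The fallback sets out from 22. An excess of pyridinium tribromide (2.1 equiv, CH2Cl2, 0 °C) brominates arene and alkene on purpose to give the tribromide F2 (aryl bromide plus 2,3-dibromo-3-methylbutyl side chain, both epimers at the CHBr carbon). Zinc dust in EtOH/THF then removes the vicinal dibromide by reductive elimination and restores the prenyl group, and the route is rejoined at 23.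

3. Step 7. The allylic copper reagent may transfer the prenyl group through its substituted terminus (reverse-prenyl adduct), and 1,4-addition to the N-alkyl lactam may be sluggish. The fallback sets out from 16. Allylmagnesium bromide is added under the same copper/Me3SiCl conditions, the enolate is selenenylated to the allyl selenide F3, and oxidation/elimination as in the step gives the 4-allyl unsaturated lactam F4. Cross-metathesis with 2-methylbut-2-ene (second-generation Grubbs catalyst, CH2Cl2, 40 °C) converts the terminal alkene into the prenyl group without touching the conjugated ring alkene, and the route is rejoined at 19.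

Further compounds
F1 | step 8 | 2-(trimethylsilyl)ethyl N-{2-[2-(tert-butyldimethylsilyloxy)propan-2-yl]-7-iodo-1-benzofuran-6-yl}-N-[1-methyl-3-(3-methylbut-2-en-1-yl)-5-oxo-2,5-dihydro-1H-pyrrol-2-yl]carbamate, aminal carbon with the spatial arrangement of 19 | CC(C)=CCC1=CC(=O)N(C)[C@@H]1N(C(=O)OCC[Si](C)(C)C)c1ccc2cc(C(C)(C)O[Si](C)(C)C(C)(C)C)oc2c1I
F2 | step 10 | tribromide: 23 with the prenyl double bond converted into the 2,3-dibromo-3-methylbutyl group, ring stereocentres as in 22, both epimers at CHBr | CC(C)(Br)C(Br)C[C@@]12CC(=O)N(C)[C@@H]1Nc1c(Br)cc3cc(C(C)(C)O)oc3c12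
F3 | step 7 | 2-(trimethylsilyl)ethyl N-[(2S)-1-methyl-5-oxo-4-(phenylselanyl)-3-(prop-2-en-1-yl)pyrrolidin-2-yl]carbamate, expected 2,3-trans-3,4-trans isomer | C[Si](C)(C)CCOC(=O)N[C@@H]1[C@@H](CC=C)[C@H]([Se]c2ccccc2)C(=O)N1C
F4 | step 7 | 2-(trimethylsilyl)ethyl N-[(2S)-1-methyl-5-oxo-3-(prop-2-en-1-yl)-2,5-dihydro-1H-pyrrol-2-yl]carbamate | C[Si](C)(C)CCOC(=O)N[C@@H]1C(CC=C)=CC(=O)N1C
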